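The readings come from a simulation for an exercise.

At early times a flask shows me the pace at which J works through its charge of G. So that is what I look for first in these runs.

| flask | G | J | remark | time |
|---|---|---|---|---|
| alpha | 0.10 M | 0.95 µM | run made earlier |  |
| zeta | 0.10 M | 0.47 µM | run made earlier |  |
| beta | 0.10 M | 0.71 µM | run made earlier |  |
| epsilon | 0.050 M | 0.95 µM | run made earlier |  |
| north-west | 0.10 M | 0.95 µM | one stirred flow tank at steady state, fed with the mixture as stated, mean residence time 5.0 h |  |
| west | 0.10 M | 0.95 µM | one stirred flow tank at steady state, fed with the mixture as stated, mean residence time 25.0 h |  |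
| north | 0.10 M (fed, over 4.00 h) | 0.95 µM | all but G at the start; G goes in evenly over 4.00 h, the run ends at 5.0 h | 5.0 h |
| south | 0.10 M | 0.95 µM | a closed flask charged with all of it at once and left for 5.0 h | 5.0 h |

- alpha (time / h: Z / %): 1.33: 6.7; 2.50: 12.7; 4.00: 18.8; 5.00: 22.3
- zeta (time / h: Z / %): 0.250: 0.8; 0.500: 1.8; 1.33: 4.0; 3.00: 7.4
- beta (time / h: Z / %): 0.417: 1.4; 1.00: 4.4; 2.00: 8.4; 3.00: 10.7
- epsilon (time / h: Z / %): 0.417: 3.5; 1.00: 6.5; 2.00: 12.5; 3.00: 17.7

(standard deviation of a reading: 0.5 percentage points)

- the stated concentrations are those of everything mixed, before any reaction; amounts are the same in each set-up
- the feed brings no volume worth counting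
- the earlier runs were made in a closed, stirred flask
- a reading or a percentage of Z counts all its forms, free or not

* the set-up with the highest amount of Z at the outlet or at the end, in percent of the G put in ("none" if the first two lie within 2 percentage points) (north-west / west / north / south / none)
* amount of Z at the outlet or at the end, in percent of the G put in, north-west
* amount of Z at the outlet or at the end, in percent of the G put in, west
* amount of Z at the outlet or at the end, in percent of the G put in, north
* amount of Z at the outlet or at the end, in percent of the G put in, south

At the first reading of alpha, Z stands at 6.7 % of the charge after 1.33 h. From that reading, which carries a scatter of 0.5 percentage points, I take the early pace (the initial rate). The turnover clock, the time J in this recipe needs to turn one whole charge at that early pace, is 19.9 h. For a flask with this charge of G and this J, the turnover count is its time divided by the clock, and its fraction of Z is that count times a pace share, the mean pace held against the early one.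

Now the middle. Alpha has 18.8 % at 4.00 h, and the stretch to 5.00 h runs at 0.695 of the early pace. As a reading, that loss of pace is larger than the fraction turned into Z, but it rests on the difference of two scattered readings, so I hold it loosely. Epsilon, with half the G, still makes Z in amount at 0.645 of alpha's early pace.

At the end of alpha, Z is 22.3 %, and south repeats that recipe. South, north and north-west each have a count of 0.252; west has 1.26. To pass alpha's final reading, west needs a pace share of just 0.177, which is well below the 0.645 that epsilon shows near its start. That epsilon figure belongs to an early moment, while west is a steady tank with Z in it, so it is a rough yardstick. My own reckoning puts west ahead of south, and north-west and north share south's count.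

The forecast gives 19 % for north-west, 40 % for west, 15 % for north and 22.5 % for south, with west best, and it warns: “The long residence time is the most uncertain”.

West gives 40.6 %, more than north-west at 20.9 %, north at 16.1 % and south at 23.6 %.

    G + J → Z + J, rate k1*[G]^2*[J]/(1 + ([G]/Kh1)^2) (43.0 mM, k = 3.60 × 10⁶ /M²/h)
    G + Z ⇌ D, settled at all times (K = 210 /M)

In west, G stands at 25.3 % of its charge. West's pace share comes to 0.322, above the 0.177 it needed. North, left ten times as long, to 50.0 h, has a count of 2.51 and gives 57.9 %, a pace share of 0.230.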